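**Retrosynthetic overview**

1. Target ⇐ acid hydrolysis of four methoxymethyl groups ⇐ esterification of the side-chain allylic alcohol with protected p-coumaric acid; aryl ketone ⇐ Weinreb amide plus ortho-lithiated bis(methoxymethyl) hydroquinone.
2. Quaternary C2 of the oxepine (ring O, CO2H, CH2C(O)Ar, ring CH2) ⇐ enantioselective alkylation of the enediolate of the oxepine-2-carboxylic acid with a bromoacetamide under a chiral lithium amide.
3. Oxepine ring ⇐ radical fragmentation of a 2-oxabicyclo[3.2.0]heptane: its ring-fusion bond, which is not in the target, breaks with release of cyclobutane strain because one bridgehead carries the ring oxygen and the ester (captodative radical); this sets the ring alkene (oxepine C5=C6) beside the side chain.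
4. Bicycle ⇐ [2+2] photocycloaddition of ethene to methyl 4-oxo-4,5-dihydrofuran-2-carboxylate. Enabling feature: the O1–C2(CO2Me)=C3H–C4=O unit of the furanone ring, a β-alkoxy enone whose C2=C3 double bond takes up the two ethene carbons (future oxepine C3 and C4) at the future oxepine C2 and C5.
5. Ring order: furanone (step 2) → cyclobutane fused to it (step 3) → seven-membered ring by cleavage of the shared bond (step 7); the side chain comes from carboalumination/oxirane opening and is joined as a Grignard reagent.

Key step: step 3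

Assumption: the chiral lithium amide alkylation (step 9) on this cyclic α-alkoxy enediolate is taken to give useful induction, whose sense is not assigned in advance; the first run shows which enantiomer of the amine gives the (R)-acid.

Step 1
Reactants: 1 1-[(tert-butyldimethylsilyl)oxy]propan-2-one; 2 dimethyl oxalate
Product: 4 methyl 5-[(tert-butyldimethylsilyl)oxy]-2,4-dioxopentanoate, via lithium enolate 3 (not isolated)
Conditions: LiN(SiMe3)2 (2.1 equiv), THF, −78 °C; 2, −78 → 0 °C; 1 M HCl work-up at 0 °C
Reagents that add atoms: none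
Why: Kinetic deprotonation at the methyl group (the siloxymethylene side is hindered and less acidic) followed by crossed Claisen condensation with the non-enolisable oxalate should give the 2,4-diketo ester, drained from the equilibrium as its lithium diketonate.

Step 2
Reactants: 4 silyloxy diketo ester
Product: 6 methyl 4-oxo-4,5-dihydrofuran-2-carboxylate, via hydroxy diketo ester 5 (not isolated)
Conditions: 2 M aq. HCl, THF, rt; then TsOH·H2O (cat.), toluene, 4 Å molecular sieves, 50 °C; used at once
Reagents that add atoms: none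
Why: Acidic desilylation frees the primary alcohol, which adds to the activated C2 keto group (5-exo hemiketal) and dehydrates to the vinylogous ester, the standard cyclodehydration of α′-hydroxy 1,3-diketones to 3(2H)-furanones.

Step 3
Reactants: 6 methyl 4-oxo-4,5-dihydrofuran-2-carboxylate; 7 ethene
Product: 8 methyl cis-4-oxo-2-oxabicyclo[3.2.0]heptane-1-carboxylate (racemic)
Conditions: hν (350 nm, Pyrex), CH2Cl2 saturated with 7 (continuous bubbling), 0.02 M, −78 °C
Reagents that add atoms: none
Why: Excitation of the β-alkoxy enone chromophore of 6 and intersystem crossing should give the triplet enone, which adds to ethene at C2 or C3 of the furanone to form a triplet 1,4-biradical that closes after spin inversion, so that both new C–C bonds (furanone C2–CH2 and C3–CH2) are made in one operation. The closest known reaction type is the enone–alkene [2+2] photocycloaddition of 3(2H)-furanones and of pyranone- and chromone-2-carboxylates with simple alkenes, the first half of a de Mayo-type sequence. The cyclobutane is closed by radical–radical recombination of the 1,4-biradical onto the existing five-membered ring, giving the 2-oxabicyclo[3.2.0]heptane. The two new bridgehead stereocentres can only be cis, since a trans-fused bicyclo[3.2.0]heptane is too strained, and the racemate is of no consequence because both centres are erased in step 7. The step needs cross-addition to win over photodimerisation of 6, which the large excess of ethene at low temperature and high dilution should secure, while the substrate offers only one photoreactive C=C bond and ethene, being symmetric, raises no regiochemical question.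

Step 4
Reactants: 9 tert-butyldimethyl(prop-2-yn-1-yloxy)silane; 10 oxirane
Product: 12 (E)-5-[(tert-butyldimethylsilyl)oxy]-4-methylpent-3-en-1-ol, via alkenylalane 11 (not isolated)
Conditions: Me3Al (2.5 equiv), Cp2ZrCl2 (0.25 equiv), CH2Cl2, 0 °C → rt; then n-BuLi (1.0 equiv), THF, −78 °C; 10, −78 → 0 °C; 1 M HCl work-up
Reagents that add atoms: trimethylaluminium, C[Al](C)C
Why: Zirconium-catalysed methylalumination (Negishi carboalumination) adds methyl and aluminium syn across the alkyne with aluminium at the terminal carbon, and the derived alanate opens oxirane with retention, which fixes the (E) trisubstituted alkene.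

Step 5
Reactants: 12 homoallylic alcohol
Product: 13 (E)-[(5-bromo-2-methylpent-2-en-1-yl)oxy](tert-butyl)dimethylsilane
Conditions: CBr4, PPh3, CH2Cl2, 0 °C
Reagents that add atoms: tetrabromomethane, BrC(Br)(Br)Br
Why: Appel bromination (SN2 at the primary carbinol) should leave the allylic silyl ether and the alkene geometry untouched.

Step 6
Reactants: 13 homoallylic bromide; 8 bicyclic keto ester
Product: 16 methyl 4-{(E)-5-[(tert-butyldimethylsilyl)oxy]-4-methylpent-3-en-1-yl}-4-[(2-methoxy-2-oxoacetyl)oxy]-2-oxabicyclo[3.2.0]heptane-1-carboxylate (racemic cis-fused mixture of C4 epimers), via Grignard reagent 14 (not isolated), via bromomagnesium alkoxide 15 (not isolated)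
Conditions: Mg, THF, 40 °C (13 → 14); 8, LaCl3·2LiCl (1.0 equiv), THF, −78 → 0 °C; then ClC(O)CO2Me (2 equiv), DMAP (0.1 equiv), −78 °C → rt
Reagents that add atoms: methyl chlorooxoacetate, COC(=O)C(=O)Cl
Why: Lanthanide-promoted Grignard 1,2-addition to the ketone (faster than attack on the hindered bridgehead ester, with little enolisation) followed by O-acylation of the alkoxide should give the tertiary methyl oxalate, whose new carbinol centre may form as a mixture because this carbon becomes sp2 in step 7.

Step 7
Reactants: 16 tertiary methyl oxalate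
Product: 17 methyl 6-{(E)-5-[(tert-butyldimethylsilyl)oxy]-4-methylpent-3-en-1-yl}-2,3,4,7-tetrahydrooxepine-2-carboxylate (racemic)
Conditions: Bu3SnH (1.3 equiv, slow addition), AIBN (0.2 equiv), toluene, 110 °C
Reagents that add atoms: none
Why: Tin hydride deoxygenation of the tert-alkyl methyl oxalate gives the tertiary cyclobutylcarbinyl radical, whose β-scission of the ring-fusion bond is driven by cyclobutane strain release and by formation of the captodative radical flanked by ring oxygen and ester, so that the oxepine and its trisubstituted alkene are set regiospecifically before hydrogen transfer from Bu3SnH.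

Step 8
Reactants: 17 racemic oxepine methyl ester
Product: 18 6-{(E)-5-[(tert-butyldimethylsilyl)oxy]-4-methylpent-3-en-1-yl}-2,3,4,7-tetrahydrooxepine-2-carboxylic acid (racemic)
Conditions: LiOH·H2O (3 equiv), THF/H2O 3:1, rt; 1 M HCl to pH 3 at 0 °C
Reagents that add atoms: lithium hydroxide, [Li+].[OH-]
Why: Saponification (BAc2) of the unhindered α-alkoxy methyl ester, to which the silyl ether and both alkenes are inert at room temperature.

Step 9
Reactants: 18 racemic oxepine acid; 19 2-bromo-N-methoxy-N-methylacetamide
Product: 21 (R)-6-{(E)-5-[(tert-butyldimethylsilyl)oxy]-4-methylpent-3-en-1-yl}-2-{2-[methoxy(methyl)amino]-2-oxoethyl}-2,3,4,7-tetrahydrooxepine-2-carboxylic acid, via dilithium enediolate 20 (not isolated)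
Conditions: C2-symmetric N,N′-bis[1-phenyl-2-(piperidin-1-yl)ethyl]propane-1,3-diamine (1.05 equiv, enantiomer chosen for the (R) configuration of 21), n-BuLi (4.1 equiv), THF, 0 °C; then 19 (1.5 equiv), −78 °C; 1 M HCl work-up (amine recovered by extraction)
Reagents that add atoms: none
Why: Chiral lithium amide-mediated enantioselective alkylation of a carboxylic acid enediolate, a reaction type established for α-oxygenated acids and tetrasubstituted centres: the dilithium amide forms a mixed aggregate with 20, whose ring fixes the enolate geometry, and shields one face so that SN2 attack on the bromoacetamide from the other face sets the (R) quaternary centre.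

Step 10
Reactants: 22 hydroquinone
Product: 23 1,4-bis(methoxymethoxy)benzene
Conditions: NaH (2.5 equiv), DMF, 0 °C; MOMCl (2.4 equiv), 0 °C → rt
Reagents that add atoms: chloromethyl methyl ether, COCCl
Why: Williamson-type O-alkylation of the bis-phenoxide with the reactive chloromethyl ether.

Step 11
Reactants: 23 1,4-bis(methoxymethoxy)benzene; 21 (R)-acid Weinreb amide
Product: 25 (R)-2-{2-[2,5-bis(methoxymethoxy)phenyl]-2-oxoethyl}-6-{(E)-5-[(tert-butyldimethylsilyl)oxy]-4-methylpent-3-en-1-yl}-2,3,4,7-tetrahydrooxepine-2-carboxylic acid, via aryllithium 24 (not isolated)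
Conditions: 23 (3.0 equiv), n-BuLi (2.9 equiv), THF, 0 °C; then 21, THF, −78 → −30 °C; sat. aq. NH4Cl, then pH 4 buffer
Reagents that add atoms: none
Why: Directed ortho-lithiation (all four ring positions are equivalent) and ketone synthesis by addition to the Weinreb amide, whose chelated tetrahedral intermediate stops over-addition and keeps the β-alkoxy ketone masked from base until work-up, while the hindered lithium carboxylate formed by the first equivalent is not attacked.

Step 12
Reactants: 25 keto acid
Product: 26 methoxymethyl (R)-2-{2-[2,5-bis(methoxymethoxy)phenyl]-2-oxoethyl}-6-{(E)-5-[(tert-butyldimethylsilyl)oxy]-4-methylpent-3-en-1-yl}-2,3,4,7-tetrahydrooxepine-2-carboxylate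
Conditions: MOMCl (1.5 equiv), i-Pr2NEt (2.0 equiv), CH2Cl2, 0 °C
Reagents that add atoms: chloromethyl methyl ether, COCCl
Why: O-alkylation of the carboxylate under weakly basic conditions that should not trigger β-elimination of the ring oxygen from the β-alkoxy ketone.

Step 13
Reactants: 26 silyl ether
Product: 27 methoxymethyl (R)-2-{2-[2,5-bis(methoxymethoxy)phenyl]-2-oxoethyl}-6-[(E)-5-hydroxy-4-methylpent-3-en-1-yl]-2,3,4,7-tetrahydrooxepine-2-carboxylate
Conditions: HF·pyridine, pyridine, THF, 0 °C → rt
Reagents that add atoms: none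
Why: Fluoride-mediated desilylation of the primary silyl ether under buffered, non-basic conditions to which the acetal-type methoxymethyl groups are stable.

Step 14
Reactants: 28 4-(methoxymethoxy)benzaldehyde; 29 malonic acid
Product: 30 (E)-3-[4-(methoxymethoxy)phenyl]prop-2-enoic acid
Conditions: pyridine, piperidine (0.1 equiv), 90 °C
Reagents that add atoms: none
Why: Knoevenagel–Doebner condensation with decarboxylation gives the (E)-cinnamic acid under thermodynamic control.

Step 15
Reactants: 27 allylic alcohol; 30 protected coumaric acid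
Product: 31 methoxymethyl (R)-2-{2-[2,5-bis(methoxymethoxy)phenyl]-2-oxoethyl}-6-[(E)-5-({(E)-3-[4-(methoxymethoxy)phenyl]prop-2-enoyl}oxy)-4-methylpent-3-en-1-yl]-2,3,4,7-tetrahydrooxepine-2-carboxylate
Conditions: EDC·HCl (1.5 equiv), DMAP (0.2 equiv), CH2Cl2, 0 °C → rt
Reagents that add atoms: none
Why: Steglich esterification of the unhindered primary allylic alcohol, without allylic transposition because the C–O bond of the alcohol is not broken.

Step 16
Reactants: 31 fully protected ester
Product: 32 (R)-2-[2-(2,5-dihydroxyphenyl)-2-oxoethyl]-6-[(E)-5-{[(E)-3-(4-hydroxyphenyl)prop-2-enoyl]oxy}-4-methylpent-3-en-1-yl]-2,3,4,7-tetrahydrooxepine-2-carboxylic acid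
Conditions: 3 M aq. HCl, THF, 40 °C
Reagents that add atoms: none
Why: Acid hydrolysis of the three aryl methoxymethyl ethers and the methoxymethyl ester (acetal cleavage) avoids base, to which the β-alkoxy ketone and the hydroquinone are sensitive, and the quaternary centre has no acidic hydrogen and cannot epimerise.

**Compound list**

1 | 1-[(tert-butyldimethylsilyl)oxy]propan-2-one | CC(=O)CO[Si](C)(C)C(C)(C)C | starting material
2 | dimethyl oxalate | COC(=O)C(=O)OC | starting material
3 | lithium 3-[(tert-butyldimethylsilyl)oxy]prop-1-en-2-olate | [Li+].C=C([O-])CO[Si](C)(C)C(C)(C)C | intermediate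
4 | methyl 5-[(tert-butyldimethylsilyl)oxy]-2,4-dioxopentanoate | COC(=O)C(=O)CC(=O)CO[Si](C)(C)C(C)(C)C | intermediate
5 | methyl 5-hydroxy-2,4-dioxopentanoate | COC(=O)C(=O)CC(=O)CO | intermediate
6 | methyl 4-oxo-4,5-dihydrofuran-2-carboxylate | COC(=O)C1=CC(=O)CO1 | intermediate
7 | ethene | C=C | starting material
8 | methyl cis-4-oxo-2-oxabicyclo[3.2.0]heptane-1-carboxylate (racemic, one enantiomer drawn) | COC(=O)[C@@]12CC[C@@H]1C(=O)CO2 | intermediate
9 | tert-butyldimethyl(prop-2-yn-1-yloxy)silane | C#CCO[Si](C)(C)C(C)(C)C | starting material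
10 | oxirane | C1CO1 | starting material
11 | (E)-{3-[(tert-butyldimethylsilyl)oxy]-2-methylprop-1-en-1-yl}dimethylalane | C[Al](C)/C=C(\C)CO[Si](C)(C)C(C)(C)C | intermediate
12 | (E)-5-[(tert-butyldimethylsilyl)oxy]-4-methylpent-3-en-1-ol | OCC/C=C(\C)CO[Si](C)(C)C(C)(C)C | intermediate
13 | (E)-[(5-bromo-2-methylpent-2-en-1-yl)oxy](tert-butyl)dimethylsilane | BrCC/C=C(\C)CO[Si](C)(C)C(C)(C)C | intermediate
14 | (E)-{5-[(tert-butyldimethylsilyl)oxy]-4-methylpent-3-en-1-yl}magnesium bromide | Br[Mg]CC/C=C(\C)CO[Si](C)(C)C(C)(C)C | intermediate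
15 | bromomagnesium alkoxide of the tertiary carbinol (racemic cis-fused bicycle, both C4 epimers) | COC(=O)[C@@]12CC[C@@H]1C(CC/C=C(\C)CO[Si](C)(C)C(C)(C)C)(O[Mg]Br)CO2 | intermediate
16 | methyl 4-{(E)-5-[(tert-butyldimethylsilyl)oxy]-4-methylpent-3-en-1-yl}-4-[(2-methoxy-2-oxoacetyl)oxy]-2-oxabicyclo[3.2.0]heptane-1-carboxylate (racemic cis-fused, both C4 epimers) | COC(=O)[C@@]12CC[C@@H]1C(CC/C=C(\C)CO[Si](C)(C)C(C)(C)C)(OC(=O)C(=O)OC)CO2 | intermediate
17 | methyl 6-{(E)-5-[(tert-butyldimethylsilyl)oxy]-4-methylpent-3-en-1-yl}-2,3,4,7-tetrahydrooxepine-2-carboxylate (racemic) | C/C(=C\CCC1=CCCC(C(=O)OC)OC1)CO[Si](C)(C)C(C)(C)C | intermediate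
18 | 6-{(E)-5-[(tert-butyldimethylsilyl)oxy]-4-methylpent-3-en-1-yl}-2,3,4,7-tetrahydrooxepine-2-carboxylic acid (racemic) | C/C(=C\CCC1=CCCC(C(=O)O)OC1)CO[Si](C)(C)C(C)(C)C | intermediate
19 | 2-bromo-N-methoxy-N-methylacetamide | CON(C)C(=O)CBr | starting material
20 | dilithium enediolate of 18 | C/C(=C\CCC1=CCCC(=C([O-])[O-])OC1)CO[Si](C)(C)C(C)(C)C.[Li+].[Li+] | intermediate
21 | (R)-6-{(E)-5-[(tert-butyldimethylsilyl)oxy]-4-methylpent-3-en-1-yl}-2-{2-[methoxy(methyl)amino]-2-oxoethyl}-2,3,4,7-tetrahydrooxepine-2-carboxylic acid | C/C(=C\CCC1=CCC[C@@](CC(=O)N(C)OC)(C(=O)O)OC1)CO[Si](C)(C)C(C)(C)C | intermediate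
22 | hydroquinone | Oc1ccc(O)cc1 | starting material
23 | 1,4-bis(methoxymethoxy)benzene | COCOc1ccc(OCOC)cc1 | intermediate
24 | 2,5-bis(methoxymethoxy)phenyllithium | [Li]c1cc(OCOC)ccc1OCOC | intermediate
25 | (R)-2-{2-[2,5-bis(methoxymethoxy)phenyl]-2-oxoethyl}-6-{(E)-5-[(tert-butyldimethylsilyl)oxy]-4-methylpent-3-en-1-yl}-2,3,4,7-tetrahydrooxepine-2-carboxylic acid | C/C(=C\CCC1=CCC[C@@](CC(=O)c2cc(OCOC)ccc2OCOC)(C(=O)O)OC1)CO[Si](C)(C)C(C)(C)C | intermediate
26 | methoxymethyl ester of 25 | C/C(=C\CCC1=CCC[C@@](CC(=O)c2cc(OCOC)ccc2OCOC)(C(=O)OCOC)OC1)CO[Si](C)(C)C(C)(C)C | intermediate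
27 | methoxymethyl (R)-2-{2-[2,5-bis(methoxymethoxy)phenyl]-2-oxoethyl}-6-[(E)-5-hydroxy-4-methylpent-3-en-1-yl]-2,3,4,7-tetrahydrooxepine-2-carboxylate | C/C(=C\CCC1=CCC[C@@](CC(=O)c2cc(OCOC)ccc2OCOC)(C(=O)OCOC)OC1)CO | intermediate
28 | 4-(methoxymethoxy)benzaldehyde | COCOc1ccc(C=O)cc1 | starting material
29 | malonic acid | OC(=O)CC(=O)O | starting material
30 | (E)-3-[4-(methoxymethoxy)phenyl]prop-2-enoic acid | COCOc1ccc(/C=C/C(=O)O)cc1 | intermediate
31 | methoxymethyl (R)-2-{2-[2,5-bis(methoxymethoxy)phenyl]-2-oxoethyl}-6-[(E)-5-({(E)-3-[4-(methoxymethoxy)phenyl]prop-2-enoyl}oxy)-4-methylpent-3-en-1-yl]-2,3,4,7-tetrahydrooxepine-2-carboxylate | C/C(=C\CCC1=CCC[C@@](CC(=O)c2cc(OCOC)ccc2OCOC)(C(=O)OCOC)OC1)COC(=O)/C=C/c1ccc(OCOC)cc1 | intermediate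
32 | (R)-2-[2-(2,5-dihydroxyphenyl)-2-oxoethyl]-6-[(E)-5-{[(E)-3-(4-hydroxyphenyl)prop-2-enoyl]oxy}-4-methylpent-3-en-1-yl]-2,3,4,7-tetrahydrooxepine-2-carboxylic acid | C/C(=C\CCC1=CCC[C@@](CC(=O)c2cc(O)ccc2O)(C(=O)O)OC1)COC(=O)/C=C/c1ccc(O)cc1 | target

**Step count**

Total: 16 steps. Longest linear sequence: 12 steps (1, 2, 3, 6, 7, 8, 9, 11, 12, 13, 15, 16). The side chain (steps 4–5), the arene (step 10) and the cinnamic acid (step 14) are convergent branches.

**Steps most likely to fail, with fallbacks**

Step 9. The mixed aggregate of a seven-membered α-alkoxy enediolate may give low facial selectivity, and proton transfer from the enediolate to the acidic bromoacetamide may compete with alkylation. The fallback replaces reagent-controlled induction by classical resolution. It sets out from 17: deprotonation with LiN(i-Pr)2 in THF at −78 °C and alkylation with 19 should give the racemic alkylated methyl ester F1. Hydrolysis with LiOH in THF/H2O should give the racemic acid F2. Fractional crystallisation of its salt with 1-phenylethylamine (whichever enantiomer gives the less soluble salt of the (R)-acid) should give the diastereomerically pure ammonium salt F3. Acidification returns to the route at 21.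

Step 7. The tertiary radical may open the exocyclic cyclobutane bond, which overlaps better with the radical centre, or may take hydrogen from the tin hydride before it fragments. The fallback is heterolytic. It sets out from 8 and 14: the Grignard addition of step 6 with an aqueous NH4Cl quench instead of acylation should give the tertiary alcohol F4. Treatment with TMSOTf and Et3SiH in CH2Cl2 at −78 °C ionises the carbinol in a Grob fragmentation in which only the ring-fusion bond is antiperiplanar to the lone pair of the ring oxygen. This should give the cyclic oxocarbenium triflate F5 (not isolated), which the silane reduces in the same flask. The sequence returns to the route at 17.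

Step 3. The 2-unsubstituted furanone 6 may photodimerise, drift to its 3-hydroxyfuran tautomer or decompose before it adds ethene. The fallback closes the oxepine by ring-closing metathesis and bypasses steps 1–3, 6 and 7. It sets out from 14: CuI-catalysed carbomagnesiation of prop-2-yn-1-ol with 14, then protonolysis, should give the 2-substituted allylic alcohol F6. Methyl hex-5-enoate is brominated (LiN(i-Pr)2, Me3SiCl, then N-bromosuccinimide) to methyl 2-bromohex-5-enoate F7. Williamson etherification of the sodium alkoxide of F6 (NaH, THF, 0 °C) with F7 should give the diene ether F8. Ring-closing metathesis with the second-generation Grubbs catalyst RuCl2(=CHPh)(PCy3)(H2IMes) in CH2Cl2 at 40 °C returns to the route at 17.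

**Further compounds**

F1 | step 9 | methyl 6-{(E)-5-[(tert-butyldimethylsilyl)oxy]-4-methylpent-3-en-1-yl}-2-{2-[methoxy(methyl)amino]-2-oxoethyl}-2,3,4,7-tetrahydrooxepine-2-carboxylate (racemic) | C/C(=C\CCC1=CCCC(CC(=O)N(C)OC)(C(=O)OC)OC1)CO[Si](C)(C)C(C)(C)C
F2 | step 9 | 6-{(E)-5-[(tert-butyldimethylsilyl)oxy]-4-methylpent-3-en-1-yl}-2-{2-[methoxy(methyl)amino]-2-oxoethyl}-2,3,4,7-tetrahydrooxepine-2-carboxylic acid (racemic) | C/C(=C\CCC1=CCCC(CC(=O)N(C)OC)(C(=O)O)OC1)CO[Si](C)(C)C(C)(C)C
F3 | step 9 | 1-phenylethylammonium salt of 21 (one enantiomer of the amine, drawn without its configuration) | C/C(=C\CCC1=CCC[C@@](CC(=O)N(C)OC)(C(=O)[O-])OC1)CO[Si](C)(C)C(C)(C)C.CC([NH3+])c1ccccc1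
F4 | step 7 | methyl 4-{(E)-5-[(tert-butyldimethylsilyl)oxy]-4-methylpent-3-en-1-yl}-4-hydroxy-2-oxabicyclo[3.2.0]heptane-1-carboxylate (racemic cis-fused, both C4 epimers) | COC(=O)[C@@]12CC[C@@H]1C(O)(CC/C=C(\C)CO[Si](C)(C)C(C)(C)C)CO2
F5 | step 7 | 6-{(E)-5-[(tert-butyldimethylsilyl)oxy]-4-methylpent-3-en-1-yl}-2-(methoxycarbonyl)-4,7-dihydro-3H-oxepin-1-ium trifluoromethanesulfonate | C/C(=C\CCC1=CCCC(C(=O)OC)=[O+]C1)CO[Si](C)(C)C(C)(C)C.[O-]S(=O)(=O)C(F)(F)F
F6 | step 3 | 2-{(E)-5-[(tert-butyldimethylsilyl)oxy]-4-methylpent-3-en-1-yl}prop-2-en-1-ol | C=C(CO)CC/C=C(\C)CO[Si](C)(C)C(C)(C)C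
F7 | step 3 | methyl 2-bromohex-5-enoate (racemic) | C=CCCC(Br)C(=O)OC
F8 | step 3 | methyl 2-[(2-{(E)-5-[(tert-butyldimethylsilyl)oxy]-4-methylpent-3-en-1-yl}prop-2-en-1-yl)oxy]hex-5-enoate (racemic) | C=CCCC(OCC(=C)CC/C=C(\C)CO[Si](C)(C)C(C)(C)C)C(=O)OC
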